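The route rests on hiding the target inside a tricyclic ether: the C1 ester oxygen and the C10 methyl carbon of the spiro[4.5]decane are tied as a tetrahydrofuran (C1–O–CH2–C10). One pot then builds the cyclohexenone ring on a limonene-derived acetylcyclopentene: a γ-hydroxy enone adds by oxa-Michael/Michael reaction, which makes the quaternary spiro bond C5–C10 cis to the new C1–O bond, and the resulting 1,5-diketone closes by aldol condensation to the C6=C7 enone. The step exploits the cis arrangement of O–C1, C10 and the C10 methyl around spiro atom C5 (rings: cyclopentane, cyclohexenone). Acylative ether opening with senecioyl iodide, deiodination and C9 acetoxylation finish the synthesis.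

Key step: step 4

Remark: locants in the text follow the spiro[4.5]decane numbering of the target (C1 carries the senecioate, C3 the isopropenyl group, C5 is the spiro atom, C6(CH3)=C7–C8(=O) is the enone, C9 carries OAc, C10 the secondary methyl).

Step 1
Reactants: 1 (1S,2S,4R)-limonene-1,2-diol
Product: 2 (3R)-6-oxo-3-(prop-1-en-2-yl)heptanal
Conditions: NaIO4, THF/H2O, 0 °C to rt
Reagents that add atoms: none
Why: Periodate glycol cleavage (Malaprade reaction) of the vicinal diol should give the keto aldehyde without touching the isopropenyl group or the stereocentre.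

Step 2
Reactants: 2 (3R)-6-oxo-3-(prop-1-en-2-yl)heptanal
Product: 3 1-[(4S)-4-(prop-1-en-2-yl)cyclopent-1-en-1-yl]ethan-1-one
Conditions: piperidine, AcOH (cat.), toluene, reflux, Dean–Stark
Reagents that add atoms: none
Why: Intramolecular aldol condensation under piperidinium acetate, a known transformation of this keto aldehyde, in which the methylene next to the ketone adds to the aldehyde and dehydration gives the conjugated acetylcyclopentene; the stereocentre is not involved (its descriptor changes only by CIP priority).

Step 3
Reactants: 4 glycolaldehyde dimer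
Product: 6 (E)-5-hydroxypent-3-en-2-one, via glycolaldehyde 5 (not isolated)
Conditions: Ph3P=CHC(O)CH3, THF, reflux
Reagents that add atoms: 1-(triphenylphosphoranylidene)propan-2-one, CC(=O)C=P(c1ccccc1)(c1ccccc1)c1ccccc1
Why: Wittig olefination of the monomeric aldehyde, released from the dimer on heating, with a stabilised ylide should give the E enone.

Step 4
Reactants: 3 1-[(4S)-4-(prop-1-en-2-yl)cyclopent-1-en-1-yl]ethan-1-one (in excess); 6 (E)-5-hydroxypent-3-en-2-one
Product: 8 oxymethylene-bridged tricyclic enone (C1–O–CH2–C10 tetrahydrofuran on the 6-methyl-3-isopropenylspiro[4.5]dec-6-en-8-one core; 1S,3R,5S,10S), via bicyclic diketone 7 (not isolated)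
Conditions: KOtBu (0.2 equiv), THF, −20 °C, slow addition of 6 to 3 (3 equiv); then AcOH, pyrrolidine, 4 Å MS, 60 °C (one pot)
Reagents that add atoms: none
Why: The alkoxide of 6 should add reversibly to the β-carbon of enone 3 (oxa-Michael, C1–O bond), and the C5 enolate formed in this way closes the tetrahydrofuran by 5-exo-trig Michael addition to the tethered enone (C5–C10 bond, diketone 7); after acidification, pyrrolidine condenses with the unhindered side-chain ketone, its methyl-side enamine attacks the acetyl carbonyl (6-enolexo-exo-trig aldol) and loss of water gives the C6=C7 enone. The closest known reactions are the domino oxa-Michael/Michael tetrahydrofuran annulation of γ-hydroxy enones and the amine-mediated aldol condensation of the Robinson annulation (Hajos–Parrish type). C1 and C5: the five-membered ring can only be cis-fused, so C10 is delivered to the face of the new C1–O bond, and because the oxa-Michael step is reversible the C–C closure should select the bicycle that carries the isopropenyl group on its convex face (oxygen anti to isopropenyl, controlled by the isopropenyl-bearing stereocentre of 3). C10: the oxopropyl chain should take the convex face, cis to the acetyl group, which is also the only epimer able to close the cis-fused cyclohexenone, and retro-Michael equilibration can feed it. The step needs cross-addition of 6 to 3 to win over self-addition of 6, secured by slow addition to excess 3, and it needs aldol closure from the side-chain methyl onto the acetyl group and not the reverse, secured by the fact that only the unhindered ketone can form an enamine while the acetyl group on the fully substituted C5 cannot.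

Step 5
Reactants: 8 oxymethylene-bridged tricyclic enone
Product: 9 (1S,3R,5S,10S)-10-(iodomethyl)-6-methyl-8-oxo-3-(prop-1-en-2-yl)spiro[4.5]dec-6-en-1-yl 3-methylbut-2-enoate
Conditions: 3-methylbut-2-enoyl chloride, NaI, MeCN, 0 °C to rt, dark
Reagents that add atoms: 3-methylbut-2-enoyl chloride, CC(C)=CC(Cl)=O; sodium iodide, [Na+].[I-]
Why: Acylative ether cleavage with an acyl iodide made in the flask: O-acylation gives an acyloxonium ion that iodide should open by SN2 attack at the primary CH2 and not at the neopentyl-type C1, which leaves the senecioate on C1 with its configuration unchanged and a CH2I group on C10.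

Step 6
Reactants: 9 iodomethyl senecioate
Product: 10 (1S,3R,5S,10S)-6,10-dimethyl-8-oxo-3-(prop-1-en-2-yl)spiro[4.5]dec-6-en-1-yl 3-methylbut-2-enoate
Conditions: Bu3SnH, AIBN (cat.), PhH, 80 °C
Reagents that add atoms: none
Why: Radical chain dehalogenation, in which the primary radical should take hydrogen from the tin hydride faster than it can add to any of the alkenes (only 4-exo, 5-endo or larger-ring modes are open), turns CH2I into the C10 methyl.

Step 7
Reactants: 10 spiro enone senecioate
Product: 11 (1S,3R,5S,9S,10R)-9-acetoxy-6,10-dimethyl-8-oxo-3-(prop-1-en-2-yl)spiro[4.5]dec-6-en-1-yl 3-methylbut-2-enoate (target)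
Conditions: Mn(OAc)3·2H2O, PhH, reflux, Dean–Stark
Reagents that add atoms: manganese triacetate dihydrate, CC(=O)[O-].CC(=O)[O-].CC(=O)[O-].[Mn+3].O.O
Why: α'-Acetoxylation of the enone through its trivalent manganese enolate and the α'-keto radical should place the acetate on C9 anti to the neighbouring C10 methyl, and this epimerisable centre settles in the trans (diequatorial) arrangement.

Compound list
1 | (1S,2S,4R)-limonene-1,2-diol, (1S,2S,4R)-1-methyl-4-(prop-1-en-2-yl)cyclohexane-1,2-diol | C=C(C)[C@@H]1CC[C@](C)(O)[C@@H](O)C1 | starting material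
2 | (3R)-6-oxo-3-(prop-1-en-2-yl)heptanal | C=C(C)[C@H](CCC(C)=O)CC=O | intermediate
3 | 1-[(4S)-4-(prop-1-en-2-yl)cyclopent-1-en-1-yl]ethan-1-one, (S)-1-acetyl-4-isopropenylcyclopentene | C=C(C)[C@H]1CC=C(C1)C(C)=O | intermediate
4 | glycolaldehyde dimer, 1,4-dioxane-2,5-diol | OC1COC(O)CO1 | starting material
5 | glycolaldehyde, 2-hydroxyacetaldehyde (not isolated) | OCC=O | intermediate
6 | (E)-5-hydroxypent-3-en-2-one | CC(=O)/C=C/CO | intermediate
7 | bicyclic diketone (not isolated): cis-fused hexahydro-2H-cyclopenta[b]furan with acetyl on ring-fusion carbon 3a, 2-oxopropyl on C3 cis to the acetyl group, isopropenyl on C5 on the face opposite to the ring oxygen | C=C(C)[C@H]1C[C@H](O3)[C@](C1)(C(C)=O)[C@H](CC(C)=O)C3 | intermediate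
8 | oxymethylene-bridged tricyclic enone: (1S,3R,5S,10S)-6-methyl-3-(prop-1-en-2-yl)spiro[4.5]dec-6-en-8-one with the C1 oxygen joined through CH2 to C10 (tetrahydrofuran cis-fused at C1–C5 and at C5–C10, ring oxygen anti to isopropenyl) | C=C(C)[C@H]1C[C@H](O3)[C@]2(C1)C(C)=CC(=O)C[C@@H]2C3 | intermediate
9 | (1S,3R,5S,10S)-10-(iodomethyl)-6-methyl-8-oxo-3-(prop-1-en-2-yl)spiro[4.5]dec-6-en-1-yl 3-methylbut-2-enoate | C=C(C)[C@H]1C[C@H](OC(=O)C=C(C)C)[C@]2(C1)C(C)=CC(=O)C[C@@H]2CI | intermediate
10 | (1S,3R,5S,10S)-6,10-dimethyl-8-oxo-3-(prop-1-en-2-yl)spiro[4.5]dec-6-en-1-yl 3-methylbut-2-enoate | C=C(C)[C@H]1C[C@H](OC(=O)C=C(C)C)[C@]2(C1)C(C)=CC(=O)C[C@@H]2C | intermediate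
11 | (1S,3R,5S,9S,10R)-9-acetoxy-6,10-dimethyl-8-oxo-3-(prop-1-en-2-yl)spiro[4.5]dec-6-en-1-yl 3-methylbut-2-enoate, CNP0218315.1 | C=C(C)[C@H]1C[C@H](OC(=O)C=C(C)C)[C@]2(C1)C(C)=CC(=O)[C@@H](OC(C)=O)[C@@H]2C | target

Total step count: 7. Longest linear sequence: 6 steps (steps 1, 2, 4, 5, 6, 7); step 3 is a one-step side branch.

Steps most likely to fail

Step 4. Two processes may spoil it. The aldol closure may run in the reverse sense, with the acetyl methyl attacking the side-chain ketone; on steric and electronic grounds this is the intrinsically easier direction for the free diketone. Self-addition or base-induced isomerisation of the hydroxy enone may also outrun its addition to the less electrophilic, trisubstituted enone 3. The fallback sets out from 3 and comes back at 8; it closes the six-membered ring by a condensation that has only one possible course and sets the enone by the Stork–Danheiser sequence. Enone 3 is combined under the same alkoxide catalysis with ethyl (E)-4-hydroxybut-2-enoate F1 (from 4 and Ph3P=CHCO2Et), a weaker acceptor that should self-add more slowly, to give the bicyclic keto ester F2. KOtBu in THF then closes the acetyl methyl onto the ester (Claisen condensation) to give the tricyclic 1,3-dione F3. MeOH, HC(OMe)3 and TsOH should form the methyl enol ether at the less hindered carbonyl, vinylogous ester F4 (ketone at C6, OMe at C8). MeLi with CeCl3 in THF at −78 °C adds to the C6 ketone to give the tertiary allylic alcohol F5, and aqueous HCl hydrolyses and transposes it to 8.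

Step 5. The acyloxonium ion may open at the wrong C–O bond or ionise at C1 with skeletal rearrangement, and adventitious HI may add to the isopropenyl group or shift the double bond of the senecioate. The fallback sets out from 8 and comes back at 10; it separates cleavage from acylation. Me2BBr in CH2Cl2 (−78 to 0 °C) should open the tetrahydrofuran at the primary carbon to give the bromo alcohol F6. Esterification with 3-methylbut-2-enoic acid, DCC and DMAP in CH2Cl2 gives the bromo senecioate F7. Bu3SnH and AIBN as in step 6 then give 10.

Step 7. The α'-keto radical may add to the isopropenyl or senecioate alkenes, oxidation may also occur at the γ-methyl, and control of the C9 configuration may be poor. The fallback sets out from 10 and comes back at 11; it is a polar Rubottom sequence. LiN(SiMe3)2 and Me3SiCl in THF at −78 °C give the cross-conjugated trimethylsilyl dienol ether F8. Dimethyldioxirane in acetone at −78 °C, attacking anti to the C10 methyl, gives the silyloxy ketone F9. Citric acid in MeOH frees the hydroxy ketone F10, and Ac2O, DMAP and pyridine give 11.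

Further compounds
F1 | step 4 | ethyl (E)-4-hydroxybut-2-enoate | CCOC(=O)/C=C/CO
F2 | step 4 | bicyclic keto ester: cis-fused hexahydro-2H-cyclopenta[b]furan with 3a-acetyl, 3-(ethoxycarbonylmethyl) cis to acetyl, 5-isopropenyl anti to the ring oxygen | C=C(C)[C@H]1C[C@H](O3)[C@](C1)(C(C)=O)[C@H](CC(=O)OCC)C3
F3 | step 4 | tricyclic 1,3-dione: the ring system of 8 with ketones at C6 and C8 and CH2 at C7 | C=C(C)[C@H]1C[C@H](O3)[C@]2(C1)C(=O)CC(=O)C[C@@H]2C3
F4 | step 4 | tricyclic vinylogous ester: the ring system of 8 with C6 ketone and C7=C8 methyl enol ether | C=C(C)[C@H]1C[C@H](O3)[C@]2(C1)C(=O)C=C(OC)C[C@@H]2C3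
F5 | step 4 | tertiary allylic alcohol from MeLi addition to F4 (C6 carbinol centre not defined) | C=C(C)[C@H]1C[C@H](O3)[C@]2(C1)C(C)(O)C=C(OC)C[C@@H]2C3
F6 | step 5 | (1S,3R,5S,10S)-10-(bromomethyl)-1-hydroxy-6-methyl-3-(prop-1-en-2-yl)spiro[4.5]dec-6-en-8-one | C=C(C)[C@H]1C[C@H](O)[C@]2(C1)C(C)=CC(=O)C[C@@H]2CBr
F7 | step 5 | (1S,3R,5S,10S)-10-(bromomethyl)-6-methyl-8-oxo-3-(prop-1-en-2-yl)spiro[4.5]dec-6-en-1-yl 3-methylbut-2-enoate | C=C(C)[C@H]1C[C@H](OC(=O)C=C(C)C)[C@]2(C1)C(C)=CC(=O)C[C@@H]2CBr
F8 | step 7 | trimethylsilyl dienol ether of 10 (C6=C7 and C8=C9, OSiMe3 on C8) | C=C(C)[C@H]1C[C@H](OC(=O)C=C(C)C)[C@]2(C1)C(C)=CC(O[Si](C)(C)C)=C[C@@H]2C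
F9 | step 7 | 9-(trimethylsilyloxy) derivative of 10 (silyloxy group trans to the C10 methyl) | C=C(C)[C@H]1C[C@H](OC(=O)C=C(C)C)[C@]2(C1)C(C)=CC(=O)[C@@H](O[Si](C)(C)C)[C@@H]2C
F10 | step 7 | 9-hydroxy derivative of 10 (hydroxyl trans to the C10 methyl) | C=C(C)[C@H]1C[C@H](OC(=O)C=C(C)C)[C@]2(C1)C(C)=CC(=O)[C@@H](O)[C@@H]2C
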